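**Strategy.** The flavone is opened across ring C at three bonds, C8a–O1, C4a–C4 and O1–C2. Ring A is supplied as a C4a–C8a aryne released from an ortho-silylaryl triflate that already carries the C5 and C6 methoxy groups and a benzyl-protected C7 oxygen; C2, C3, C4 and ring B come from a 3-arylpropiolic acid. In a single operation the aryne accepts the carboxylate oxygen at C8a and the acyl carbon at C4a, and the phenoxide then closes ring C. The step exploits the adjacency of C4a and C8a in ring A and the lone C5 methoxy group next to C4a, C8 being left as hydrogen. C8 and C3 are oxygenated afterwards and both benzyl ethers are removed last.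

Key step: step 7

Remark: flavone numbering is used (O1, C2, C3, C4, C4a, C5 to C8, C8a; ring A is the benzo ring, ring C the pyranone, ring B the 2-aryl group). The target has no stereocenter. C8 is deliberately kept as hydrogen in the aryne precursor, because an oxygen there would flank the second aryne carbon and cancel the bias from the C5 methoxy group. The precursor phenol is built from 2,3,4-trihydroxybenzaldehyde so that each oxygen is differentiated by a regiochemically defined step.

**Step 1**
Reactants: 1 2,3,4-trihydroxybenzaldehyde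
Product: 2 4-benzyloxy-2,3-dihydroxybenzaldehyde
Conditions: BnBr (1.0 equiv), NaHCO3 (1.1 equiv), DMF, 40 °C
Reagents that add atoms: benzyl bromide, BrCc1ccccc1
Why: Williamson etherification under weak-base control should alkylate only O4, because the C4 hydroxyl para to the formyl group is the most acidic and is the one ionised by NaHCO3, the C2 hydroxyl being held in a hydrogen bond to the aldehyde and the C3 hydroxyl being the least acidic.

**Step 2**
Reactants: 2 4-benzyloxy-2,3-dihydroxybenzaldehyde
Product: 3 4-benzyloxy-2,3-dimethoxybenzaldehyde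
Conditions: MeI (3 equiv), K2CO3, DMF, 40 °C
Reagents that add atoms: iodomethane, CI
Why: Exhaustive Williamson O-methylation of the two remaining phenols with K2CO3 in DMF, which is basic enough to ionise the chelated C2 hydroxyl, while the aldehyde and the benzyl ether are inert.

**Step 3**
Reactants: 3 4-benzyloxy-2,3-dimethoxybenzaldehyde
Product: 5 4-benzyloxy-2,3-dimethoxyphenol, via aryl formate 4 (not isolated)
Conditions: mCPBA, CH2Cl2, 0 °C to rt; then K2CO3 (cat.), MeOH, rt
Reagents that add atoms: 3-chloroperoxybenzoic acid, O=C(OO)c1cccc(Cl)c1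
Why: Baeyer–Villiger (Dakin-type) oxidation, in which the electron-rich aryl group (ortho methoxy, para benzyloxy) migrates in preference to hydride to give formate 4, which is methanolysed to the phenol under mild base.

**Step 4**
Reactants: 5 4-benzyloxy-2,3-dimethoxyphenol
Product: 6 4-benzyloxy-6-bromo-2,3-dimethoxyphenol
Conditions: NBS (1.0 equiv), iPr2NH (cat.), CH2Cl2, −20 to 0 °C
Reagents that add atoms: N-bromosuccinimide, O=C1CCC(=O)N1Br
Why: Electrophilic aromatic bromination directed by the free hydroxyl, the strongest donor on the ring, whose only open ortho or para site is C6; the amine-mediated NBS protocol for ortho-bromination of phenols reinforces this choice over C5 next to the benzyl ether.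

**Step 5**
Reactants: 6 4-benzyloxy-6-bromo-2,3-dimethoxyphenol
Product: 9 4-benzyloxy-2,3-dimethoxy-6-(trimethylsilyl)phenyl trifluoromethanesulfonate, via aryl silyl ether 7 (not isolated), via lithium silylphenoxide 8 (not isolated)
Conditions: HMDS, THF, 70 °C, then evaporate; n-BuLi, THF, −100 °C; Tf2O, −100 °C to rt
Reagents that add atoms: hexamethyldisilazane, C[Si](C)(C)N[Si](C)(C)C; trifluoromethanesulfonic anhydride, O=S(=O)(OS(=O)(=O)C(F)(F)F)C(F)(F)F
Why: Standard one-flask route to ortho-silylaryl triflates: O-silylation, bromine–lithium exchange at −100 °C, retro-Brook 1,3 O-to-C silyl shift to lithium phenoxide 8 and O-triflation, none of which should touch the methyl or benzyl ethers at this temperature.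

**Step 6**
Reactants: 10 1-(benzyloxy)-4-iodobenzene; 11 propiolic acid
Product: 12 3-(4-benzyloxyphenyl)propiolic acid
Conditions: Pd(PPh3)4 (2.5 mol%), DBU (2.4 equiv), DMSO, 35 °C; then 1 M HCl
Reagents that add atoms: none
Why: Copper-free Sonogashira coupling of an aryl iodide with propiolic acid as its amidinium carboxylate, run near room temperature so that the arylpropiolic acid does not decarboxylate.

**Step 7**
Reactants: 9 4-benzyloxy-2,3-dimethoxy-6-(trimethylsilyl)phenyl trifluoromethanesulfonate (1.5 equiv); 12 3-(4-benzyloxyphenyl)propiolic acid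
Product: 15 7-benzyloxy-2-(4-benzyloxyphenyl)-5,6-dimethoxychromen-4-one, via aryne 13 (not isolated), via ynone phenoxide 14 (not isolated)
Conditions: CsF (4 equiv), THF, 125 °C, sealed tube
Reagents that add atoms: none
Why: Fluoride removes the silyl group and triflate departs to give aryne 13; the cesium carboxylate of 12 adds through oxygen to C8a, and the aryl anion generated at C4a attacks the carbonyl of the aryl ester just formed through a four-membered transition state (an anionic Fries-type acyl shift) to give ketone phenoxide 14. Phenoxide 14 then closes ring C by 6-endo-dig oxa-Michael addition to the ynone, forming O1–C2, and the C3 vinyl anion is protonated by the acid and HF present. The closest known reaction type is the fluoride-mediated intermolecular C–O insertion of arynes into carboxylic acids, which gives ortho-hydroxyaryl ketones and, from arylpropiolic acids, flavones. No stereocenter is formed. The step needs regioselective oxygen attack: the C5 methoxy group next to C4a distorts the aryne and stabilises negative charge at C4a inductively, so the nucleophile should bond to the remote C8a, while C8 bears only hydrogen and exerts no opposing bias. Closure to the six-membered flavone, not the five-membered aurone, is expected for a free phenoxide adding to an aryl ynone under metal-free basic conditions.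

**Step 8**
Reactants: 15 7-benzyloxy-2-(4-benzyloxyphenyl)-5,6-dimethoxychromen-4-one
Product: 16 7-benzyloxy-2-(4-benzyloxyphenyl)-8-bromo-5,6-dimethoxychromen-4-one
Conditions: NBS (1.05 equiv), DMF, 0 °C to rt, dark
Reagents that add atoms: N-bromosuccinimide, O=C1CCC(=O)N1Br
Why: Electrophilic aromatic substitution at C8, the only unsubstituted ring A carbon, which is activated by O1 and the C7 benzyloxy group (ortho) and the C5 methoxy group (para) far more than C3 of the vinylogous ester or the ring B positions conjugated to the pyranone.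

**Step 9**
Reactants: 16 7-benzyloxy-2-(4-benzyloxyphenyl)-8-bromo-5,6-dimethoxychromen-4-one
Product: 17 7-benzyloxy-2-(4-benzyloxyphenyl)-5,6,8-trimethoxychromen-4-one
Conditions: NaOMe (excess), CuBr (20 mol%), MeOH/DMF, 110 °C
Reagents that add atoms: sodium methoxide, [Na+].[O-]C
Why: Ullmann-type copper-catalysed methoxylation of the aryl bromide, a transformation established for 8-bromoflavones, with the methyl and benzyl ethers expected to tolerate methoxide.

**Step 10**
Reactants: 17 7-benzyloxy-2-(4-benzyloxyphenyl)-5,6,8-trimethoxychromen-4-one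
Product: 19 7-benzyloxy-2-(4-benzyloxyphenyl)-3-hydroxy-5,6,8-trimethoxychromen-4-one, via boronate 18 (not isolated)
Conditions: LiN(iPr)2, THF, −78 °C; B(OMe)3, −78 °C to rt; AcOH, then 30% aq. H2O2, 0 °C to rt
Reagents that add atoms: hydrogen peroxide, OO
Why: Kinetic deprotonation at C3 by LiN(iPr)2 (the only acidic C–H, vinylic and alpha to the carbonyl, ring A being fully substituted), trapping with B(OMe)3 and oxidative 1,2-migration of boronate 18 with peroxide should give the flavonol, as known for alkoxyflavones.

**Step 11**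
Reactants: 19 7-benzyloxy-2-(4-benzyloxyphenyl)-3-hydroxy-5,6,8-trimethoxychromen-4-one
Product: 20 7-benzyloxy-2-(4-benzyloxyphenyl)-3,5,6,8-tetramethoxychromen-4-one
Conditions: MeI, K2CO3, acetone, reflux
Reagents that add atoms: iodomethane, CI
Why: Williamson O-methylation of the only free hydroxyl, the acidic 3-OH of the flavonol.

**Step 12**
Reactants: 20 7-benzyloxy-2-(4-benzyloxyphenyl)-3,5,6,8-tetramethoxychromen-4-one
Product: 21 7-hydroxy-2-(4-hydroxyphenyl)-3,5,6,8-tetramethoxychromen-4-one (target)
Conditions: H2 (1 atm), Pd/C (10 wt%), EtOAc/MeOH, rt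
Reagents that add atoms: none
Why: Catalytic hydrogenolysis cleaves both benzylic C–O bonds, while the methyl ethers and the tetrasubstituted vinylogous-ester C2=C3 bond of the pyranone should not be reduced at room temperature and 1 atm.

**Compound list**
1 | 2,3,4-trihydroxybenzaldehyde | O=Cc1ccc(O)c(O)c1O | starting material
2 | 4-benzyloxy-2,3-dihydroxybenzaldehyde | O=Cc1ccc(OCc2ccccc2)c(O)c1O | intermediate
3 | 4-benzyloxy-2,3-dimethoxybenzaldehyde | O=Cc1ccc(OCc2ccccc2)c(OC)c1OC | intermediate
4 | 4-benzyloxy-2,3-dimethoxyphenyl formate | O=COc1ccc(OCc2ccccc2)c(OC)c1OC | intermediate, not isolated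
5 | 4-benzyloxy-2,3-dimethoxyphenol | Oc1ccc(OCc2ccccc2)c(OC)c1OC | intermediate
6 | 4-benzyloxy-6-bromo-2,3-dimethoxyphenol | Oc1c(Br)cc(OCc2ccccc2)c(OC)c1OC | intermediate
7 | (4-benzyloxy-6-bromo-2,3-dimethoxyphenoxy)trimethylsilane | C[Si](C)(C)Oc1c(Br)cc(OCc2ccccc2)c(OC)c1OC | intermediate, not isolated
8 | lithium 4-benzyloxy-2,3-dimethoxy-6-(trimethylsilyl)phenoxide | [Li+].[O-]c1c([Si](C)(C)C)cc(OCc2ccccc2)c(OC)c1OC | intermediate, not isolated
9 | 4-benzyloxy-2,3-dimethoxy-6-(trimethylsilyl)phenyl trifluoromethanesulfonate | COc1c(OC)c(OCc2ccccc2)cc([Si](C)(C)C)c1OS(=O)(=O)C(F)(F)F | intermediate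
10 | 1-(benzyloxy)-4-iodobenzene | Ic1ccc(OCc2ccccc2)cc1 | starting material
11 | propiolic acid | C#CC(=O)O | starting material
12 | 3-(4-benzyloxyphenyl)propiolic acid | OC(=O)C#Cc1ccc(OCc2ccccc2)cc1 | intermediate
13 | 5-benzyloxy-3,4-dimethoxy-1,2-didehydrobenzene (aryne across C4a and C8a) | COC1=C(OC)C(OCc2ccccc2)=CC#C1 | intermediate, not isolated
14 | cesium 5-benzyloxy-2-[3-(4-benzyloxyphenyl)propioloyl]-3,4-dimethoxyphenoxide | [Cs+].[O-]c1cc(OCc2ccccc2)c(OC)c(OC)c1C(=O)C#Cc1ccc(OCc2ccccc2)cc1 | intermediate, not isolated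
15 | 7-benzyloxy-2-(4-benzyloxyphenyl)-5,6-dimethoxychromen-4-one | COc1c(OCc2ccccc2)cc2oc(-c3ccc(OCc4ccccc4)cc3)cc(=O)c2c1OC | intermediate
16 | 7-benzyloxy-2-(4-benzyloxyphenyl)-8-bromo-5,6-dimethoxychromen-4-one | COc1c(OCc2ccccc2)c(Br)c2oc(-c3ccc(OCc4ccccc4)cc3)cc(=O)c2c1OC | intermediate
17 | 7-benzyloxy-2-(4-benzyloxyphenyl)-5,6,8-trimethoxychromen-4-one | COc1c(OCc2ccccc2)c(OC)c2oc(-c3ccc(OCc4ccccc4)cc3)cc(=O)c2c1OC | intermediate
18 | dimethyl [7-benzyloxy-2-(4-benzyloxyphenyl)-5,6,8-trimethoxy-4-oxochromen-3-yl]boronate | COB(OC)c1c(-c2ccc(OCc3ccccc3)cc2)oc2c(OC)c(OCc3ccccc3)c(OC)c(OC)c2c1=O | intermediate, not isolated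
19 | 7-benzyloxy-2-(4-benzyloxyphenyl)-3-hydroxy-5,6,8-trimethoxychromen-4-one | COc1c(OCc2ccccc2)c(OC)c2oc(-c3ccc(OCc4ccccc4)cc3)c(O)c(=O)c2c1OC | intermediate
20 | 7-benzyloxy-2-(4-benzyloxyphenyl)-3,5,6,8-tetramethoxychromen-4-one | COc1c(OCc2ccccc2)c(OC)c2oc(-c3ccc(OCc4ccccc4)cc3)c(OC)c(=O)c2c1OC | intermediate
21 | 7-hydroxy-2-(4-hydroxyphenyl)-3,5,6,8-tetramethoxychromen-4-one | COc1c(O)c(OC)c2oc(-c3ccc(O)cc3)c(OC)c(=O)c2c1OC | target

**Totals.** Total step count: 12. Longest linear sequence: 11 steps (steps 1 to 5, then 7 to 12).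

**Steps most likely to fail**

Step 7. The propiolate may lose CO2 in hot fluoride before it meets the aryne, the aryl anion may be protonated before the acyl shift so that only the aryl ester forms, or the regiocontrol of oxygen attack may erode. The fallback sets out from 9 and comes back at 15, building the same C8a–O and C4a–C bonds stepwise. Triflate 9 is treated with CsF in DMF at rt and then with water. The aryne inserts into the formamide C=O bond with the same methoxy-controlled orientation, and hydrolysis should give 4-benzyloxy-6-hydroxy-2,3-dimethoxybenzaldehyde F1. Addition of the lithium acetylide of commercial 1-(benzyloxy)-4-ethynylbenzene (n-BuLi, THF, −78 °C, 2.5 equiv) should give racemic 5-benzyloxy-2-[3-(4-benzyloxyphenyl)-1-hydroxyprop-2-yn-1-yl]-3,4-dimethoxyphenol F2. Oxidation with MnO2 in CH2Cl2 should give 1-(4-benzyloxy-6-hydroxy-2,3-dimethoxyphenyl)-3-(4-benzyloxyphenyl)prop-2-yn-1-one F3. K2CO3 in acetone then closes ring C by 6-endo-dig oxa-Michael addition to give 15.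

Step 9. The hindered C8 bromide may be reduced instead of substituted, and hot methoxide may attack the pyranone or cleave the C7 benzyl ether. The fallback sets out from 16 and comes back at 17 by forming the C8–O bond through boron. Miyaura borylation (B2pin2, Pd(dppf)Cl2, KOAc, dioxane, 90 °C) should give 7-benzyloxy-2-(4-benzyloxyphenyl)-5,6-dimethoxy-8-(4,4,5,5-tetramethyl-1,3,2-dioxaborolan-2-yl)chromen-4-one F4. Oxidation with NaBO3·4H2O in THF/water should give 7-benzyloxy-2-(4-benzyloxyphenyl)-8-hydroxy-5,6-dimethoxychromen-4-one F5. Methylation with MeI and K2CO3 in acetone then gives 17.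

Step 10. Metalation at C3 may be incomplete, or the amide base may add to C2 or the carbonyl, and peroxide may over-oxidise the electron-rich product. The fallback sets out from 17 and comes back at 19 by electrophilic oxidation, which needs no strong base. Dimethyldioxirane in acetone/CH2Cl2 at 0 °C should epoxidise the C2=C3 bond to racemic 7-benzyloxy-2-(4-benzyloxyphenyl)-2,3-epoxy-5,6,8-trimethoxychroman-4-one F6. Catalytic p-toluenesulfonic acid in CH2Cl2 then opens the oxirane at C2 and loss of the C3 proton gives 19.

**Further compounds**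
F1 | step 7 | 4-benzyloxy-6-hydroxy-2,3-dimethoxybenzaldehyde | O=Cc1c(O)cc(OCc2ccccc2)c(OC)c1OC
F2 | step 7 | racemic 5-benzyloxy-2-[3-(4-benzyloxyphenyl)-1-hydroxyprop-2-yn-1-yl]-3,4-dimethoxyphenol | OC(C#Cc1ccc(OCc2ccccc2)cc1)c1c(O)cc(OCc2ccccc2)c(OC)c1OC
F3 | step 7 | 1-(4-benzyloxy-6-hydroxy-2,3-dimethoxyphenyl)-3-(4-benzyloxyphenyl)prop-2-yn-1-one | O=C(C#Cc1ccc(OCc2ccccc2)cc1)c1c(O)cc(OCc2ccccc2)c(OC)c1OC
F4 | step 9 | 7-benzyloxy-2-(4-benzyloxyphenyl)-5,6-dimethoxy-8-(4,4,5,5-tetramethyl-1,3,2-dioxaborolan-2-yl)chromen-4-one | COc1c(OCc2ccccc2)c(B2OC(C)(C)C(C)(C)O2)c2oc(-c3ccc(OCc4ccccc4)cc3)cc(=O)c2c1OC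
F5 | step 9 | 7-benzyloxy-2-(4-benzyloxyphenyl)-8-hydroxy-5,6-dimethoxychromen-4-one | COc1c(OCc2ccccc2)c(O)c2oc(-c3ccc(OCc4ccccc4)cc3)cc(=O)c2c1OC
F6 | step 10 | racemic 7-benzyloxy-2-(4-benzyloxyphenyl)-2,3-epoxy-5,6,8-trimethoxychroman-4-one (oxirane cis-fused) | COc1c(OCc2ccccc2)c(OC)c2c(c1OC)C(=O)C1OC1(c4ccc(OCc5ccccc5)cc4)O2
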